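A ratio of 0.0502 started my reckoning: the rate at which D forms divided by the rate at which E forms, as read roughly from the epsilon run, the selectivity factor. Both products form from Q, so the amount of Q cancels and time drops out of this ratio only while neither step runs back; I meant it for the opening of the flask.

| flask | Q | J | remark | time |
|---|---|---|---|---|
| epsilon | 0.80 M | 0.40 M | the very flask that is asked about, followed so far |  |
| zeta | 0.80 M | 0.80 M | run made earlier |  |
| flask | 0.80 M | 0.400 M |  | 20 min |

- epsilon (time / min: D / %, E / %): 1.50: 1, 19; 3.00: 1, 20; 5.00: 4, 20; 6.00: 3, 19
- zeta (time / min: D / %, E / %): 1.50: 0, 13; 4.00: 0, 15; 8.00: 0, 10; 20.0: 3, 8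

(each reading ± 1.5 percentage points)

- share of D in D plus E at 5.0 s
- share of D in D plus E at 20 min
- which of D and E there is more of at 20 min

- percent here means Q units held: one G counts as two
- the numbers in the tables scatter by 1.5 percentage points (one standard deviation)
- reactions considered so far: Q <-> E; Q + J -> L; Q <-> Z; 2 Q -> G; Q <-> D

In the epsilon run, the last two D readings gave 0.00636 min⁻¹ as a fraction of the charge, and the first E reading gave 0.127 min⁻¹. E barely moved by the next reading, so I treated that E rate as a floor and my ratio as leaning high.

What did this make the early share? At 5.0 s, far earlier than the first reading, I took both products as still forming at their opening rates, so the flask's share was S/(1+S), or 4.78%.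

Did that share hold to 20 min? I expected not, because in the zeta run D rose late while E fell, and its last readings gave a share of 27.3%. Epsilon's E at 6.00 min stood above zeta's at 8.00 min, so I took that reading as a ceiling for the flask. It lies below one half, so I expected E to lead.

The forecast gave 0.3% and 27%, with E ahead: “so E still leads”.

    Q ⇌ E (K = 1.50, k = 0.00490 s⁻¹)
    Q + J → L (k = 0.0190 L mol⁻¹ s⁻¹)
    Q ⇌ Z (K = 0.990, k = 0.00470 s⁻¹)
    2 Q → G (k = 0.00290 L mol⁻¹ s⁻¹)
    Q ⇌ D (K = 2.20, k = 1.30 × 10⁻⁴ s⁻¹)

The flask gave 2.61% at 5.0 s and 12.8% at 20 min, with E ahead, 14.4% against 2.11%. The relaxation half-life of Q and E, 1.41 min, is shorter than 20 min. My ratio times the flask's final E gives 0.723%, less than the D it held, so the late share no longer followed the opening ratio.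

Neither the step to D nor the step to E contains J, so my ratio gives the neighbour charged with 1.0 M of J the same 4.78%. Its computed share at 5.0 s is 2.61%, matching this flask.

(All runs are simulated on assumed constants.)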